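Ring C of the (2S)-flavanone is disconnected across C3–C4: these carbons are flanked by the O1–C2 aryl ether stereocentre on one side and the C4 carbonyl on the other, so C2 can be installed beforehand as an (S)-allylic ether of ring A and the ketone carried as a silyl enol ether. Ring-closing metathesis of the C2 vinyl group with the enol ether olefin then creates the C3=C4 bond and ring C in one operation, as the regiodefined enol ether of the flavanone. The precursor is a C-geranylated phloroacetophenone bearing the (S)-1-(3,4-dimethoxyphenyl)allyl group on its unhindered ortho oxygen, silylated at the remaining oxygens and at the enol.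

Key step: step 7

Assumption: the (Sa,Sc,Sc) enantiomer of the binaphthol-derived N,N-bis(1-phenylethyl)phosphoramidite is taken to deliver an aryloxide to the face of the cinnamyl unit that gives the (S)-ether, by analogy with the (R)-ethers and (R)-amines expected from the (Ra,Rc,Rc) ligand; the antipodal ligand is equally available should the sense prove opposite.

Step 1
Reactants: 1 2,4,6-trihydroxyacetophenone; 2 geranyl bromide
Product: 3 1-[3-[(2E)-3,7-dimethylocta-2,6-dienyl]-2,4,6-trihydroxyphenyl]ethanone (3-geranyl-2,4,6-trihydroxyacetophenone)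
Conditions: DBU (1.1 equiv), THF, 0 °C to rt
Reagents that add atoms: none
Why: C-alkylation of the ambident phloroacetophenone anion (Friedel–Crafts-type SN2 allylation at the primary allylic bromide) should give the mono-C-geranyl compound as a single regioisomer because the two free ring positions are equivalent, and the E olefin is not touched.

Step 2
Reactants: 3 3-geranyl-2,4,6-trihydroxyacetophenone
Product: 4 1-[3-geranyl-2,6-dihydroxy-4-(triisopropylsilyloxy)phenyl]ethanone
Conditions: TIPSCl (1.0 equiv), Et3N (1.1 equiv), DMAP (5 mol %), CH2Cl2, −20 to 0 °C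
Reagents that add atoms: triisopropylsilyl chloride, CC(C)[Si](Cl)(C(C)C)C(C)C
Why: Silyl ether formation should occur at the 4-hydroxyl, which is para to the acetyl group, the most acidic and the only one unable to chelate the carbonyl, and the triisopropylsilyl group is chosen over a smaller silyl group because it resists transfer to aryloxide and alkoxide in step 5.

Step 3
Reactants: 5 methyl (2E)-3-(3,4-dimethoxyphenyl)prop-2-enoate
Product: 6 (2E)-3-(3,4-dimethoxyphenyl)prop-2-en-1-ol
Conditions: iBu2AlH (2.3 equiv), CH2Cl2, −78 to 0 °C; aq KNaC4H4O6 work-up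
Reagents that add atoms: none
Why: Hydride 1,2-reduction of an α,β-unsaturated ester with iBu2AlH should give the allylic alcohol without affecting the E double bond.

Step 4
Reactants: 6 (2E)-3-(3,4-dimethoxyphenyl)prop-2-en-1-ol
Product: 7 tert-butyl (2E)-3-(3,4-dimethoxyphenyl)prop-2-enyl carbonate
Conditions: Boc2O (1.3 equiv), Bu4NHSO4 (5 mol %), 30% aq NaOH, CH2Cl2, 0 °C to rt
Reagents that add atoms: di-tert-butyl dicarbonate, CC(C)(C)OC(=O)OC(=O)OC(C)(C)C
Why: Phase-transfer O-acylation of the primary allylic alcohol should give the tert-butyl carbonate, whose later ionisation releases only carbon dioxide and hindered tert-butoxide, which spares the aryl silyl ether and does not transfer an acyl group.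

Step 5
Reactants: 4 1-[3-geranyl-2,6-dihydroxy-4-(triisopropylsilyloxy)phenyl]ethanone; 7 tert-butyl (2E)-3-(3,4-dimethoxyphenyl)prop-2-enyl carbonate
Product: 9 1-[6-[(1S)-1-(3,4-dimethoxyphenyl)allyloxy]-3-geranyl-2-hydroxy-4-(triisopropylsilyloxy)phenyl]ethanone, via lithium aryloxide 8 (not isolated)
Conditions: 4 (1.2 equiv), LiN(SiMe3)2 (1.2 equiv), THF, 0 °C; then 7 (1.0 equiv), [Ir(cod)Cl]2 (2 mol %), (Sa,Sc,Sc)-(1,1'-binaphthalene-2,2'-diyl) N,N-bis(1-phenylethyl)phosphoramidite (4 mol %, catalyst preformed with nPrNH2), THF, 50 °C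
Reagents that add atoms: none
Why: Iridium-catalysed asymmetric allylic etherification should deliver the aryloxide to the aryl-substituted terminus of the allyl intermediate, giving the branched ether with the C2 configuration set by the phosphoramidite ligand, and attack should come from O6 because O2 is flanked by the geranyl and acetyl groups and stays hydrogen-bonded to the carbonyl.

Step 6
Reactants: 9 1-[6-[(1S)-1-(3,4-dimethoxyphenyl)allyloxy]-3-geranyl-2-hydroxy-4-(triisopropylsilyloxy)phenyl]ethanone
Product: 10 [1-[6-[(1S)-1-(3,4-dimethoxyphenyl)allyloxy]-3-geranyl-2-(tert-butyldimethylsilyloxy)-4-(triisopropylsilyloxy)phenyl]vinyloxy](tert-butyl)dimethylsilane (the tert-butyldimethylsilyl enol ether of the O2-silylated ketone)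
Conditions: TBSOTf (2.5 equiv), Et3N (4 equiv), CH2Cl2, −78 to 0 °C
Reagents that add atoms: tert-butyldimethylsilyl trifluoromethanesulfonate, CC(C)(C)[Si](C)(C)OS(=O)(=O)C(F)(F)F
Why: Silylation with the silyl triflate and amine base should cap the chelated phenol and convert the methyl ketone into its silyl enol ether by soft enolisation, the acetyl methyl group being the only enolisable position, while excess amine keeps the medium free of acid that could ionise the allylic ether.

Step 7
Reactants: 10 the tert-butyldimethylsilyl enol ether of the O2-silylated ketone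
Product: 11 (2S)-4,5-bis(tert-butyldimethylsilyloxy)-2-(3,4-dimethoxyphenyl)-6-geranyl-7-(triisopropylsilyloxy)-2H-chromene
Conditions: second-generation Grubbs catalyst RuCl2(=CHPh)(H2IMes)(PCy3) (10 mol %), 1,4-benzoquinone (20 mol %), degassed toluene (0.005 M), 60 °C, argon sparge
Reagents that add atoms: none
Why: Ring-closing enol ether–olefin metathesis: the ruthenium benzylidene should exchange onto the monosubstituted vinyl group at C2, the new alkylidene should add [2+2] across the 1,1-disubstituted silyl enol ether, and cycloreversion should form C3=C4 with release of ethylene. The closest known reaction type is ruthenium-catalysed ring closure of dienes in which one olefin is a silyl enol ether, which gives cyclic silyl enol ethers including benzo-fused heterocycles, together with the closure of ortho-vinyl aryl allyl ethers to 2H-chromenes. Ring C closes as a six-membered cyclic enol ether by joining two olefins that are both held ortho on ring A, so the closure is entropically favoured and driven by loss of ethylene. No stereocentre is formed, and C2, none of whose bonds is touched, keeps the S configuration set in step 5. The step needs chemoselectivity for the terminal and enol ether olefins over the two trisubstituted geranyl olefins, which their low reactivity towards the alkylidene at 60 °C and the strained medium ring they would have to close should secure. It also needs the allylic aryl ether not to isomerise, which benzoquinone should secure by intercepting ruthenium hydrides.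

Step 8
Reactants: 11 (2S)-4,5-bis(tert-butyldimethylsilyloxy)-2-(3,4-dimethoxyphenyl)-6-geranyl-7-(triisopropylsilyloxy)-2H-chromene
Product: 12 (2S)-2-(3,4-dimethoxyphenyl)-6-[(2E)-3,7-dimethylocta-2,6-dienyl]-5,7-dihydroxy-2,3-dihydro-4H-chromen-4-one
Conditions: Bu4NF (3.5 equiv), AcOH (3.5 equiv), THF, 0 °C to rt
Reagents that add atoms: none
Why: Fluoride desilylation should cleave both aryl silyl ethers and the silyl enol ether, with acetic acid protonating the enolate at C3 at once so that the β-aryloxy ketone is never left as an enolate that could open ring C, and C2 is untouched.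

Compound list
1 | 2,4,6-trihydroxyacetophenone | CC(=O)c1c(O)cc(O)cc1O | starting material
2 | geranyl bromide, (2E)-1-bromo-3,7-dimethylocta-2,6-diene | BrC/C=C(\C)CCC=C(C)C | starting material
3 | 1-[3-geranyl-2,4,6-trihydroxyphenyl]ethanone | CC(=O)c1c(O)cc(O)c(C/C=C(\C)CCC=C(C)C)c1O | intermediate
4 | 1-[3-geranyl-2,6-dihydroxy-4-(triisopropylsilyloxy)phenyl]ethanone | CC(=O)c1c(O)cc(O[Si](C(C)C)(C(C)C)C(C)C)c(C/C=C(\C)CCC=C(C)C)c1O | intermediate
5 | methyl (2E)-3-(3,4-dimethoxyphenyl)prop-2-enoate | COC(=O)/C=C/c1ccc(OC)c(OC)c1 | starting material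
6 | (2E)-3-(3,4-dimethoxyphenyl)prop-2-en-1-ol | OC/C=C/c1ccc(OC)c(OC)c1 | intermediate
7 | tert-butyl (2E)-3-(3,4-dimethoxyphenyl)prop-2-enyl carbonate | CC(C)(C)OC(=O)OC/C=C/c1ccc(OC)c(OC)c1 | intermediate
8 | monolithium aryloxide of 4, drawn at O6 | CC(=O)c1c([O-])cc(O[Si](C(C)C)(C(C)C)C(C)C)c(C/C=C(\C)CCC=C(C)C)c1O.[Li+] | intermediate
9 | 1-[6-[(1S)-1-(3,4-dimethoxyphenyl)allyloxy]-3-geranyl-2-hydroxy-4-(triisopropylsilyloxy)phenyl]ethanone | C=C[C@H](Oc1cc(O[Si](C(C)C)(C(C)C)C(C)C)c(C/C=C(\C)CCC=C(C)C)c(O)c1C(C)=O)c1ccc(OC)c(OC)c1 | intermediate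
10 | tert-butyldimethylsilyl enol ether of 1-[6-[(1S)-1-(3,4-dimethoxyphenyl)allyloxy]-3-geranyl-2-(tert-butyldimethylsilyloxy)-4-(triisopropylsilyloxy)phenyl]ethanone | C=C[C@H](Oc1cc(O[Si](C(C)C)(C(C)C)C(C)C)c(C/C=C(\C)CCC=C(C)C)c(O[Si](C)(C)C(C)(C)C)c1C(=C)O[Si](C)(C)C(C)(C)C)c1ccc(OC)c(OC)c1 | intermediate
11 | (2S)-4,5-bis(tert-butyldimethylsilyloxy)-2-(3,4-dimethoxyphenyl)-6-geranyl-7-(triisopropylsilyloxy)-2H-chromene | COc1ccc([C@@H]2C=C(O[Si](C)(C)C(C)(C)C)c3c(cc(O[Si](C(C)C)(C(C)C)C(C)C)c(C/C=C(\C)CCC=C(C)C)c3O[Si](C)(C)C(C)(C)C)O2)cc1OC | intermediate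
12 | (2S)-2-(3,4-dimethoxyphenyl)-6-geranyl-5,7-dihydroxy-2,3-dihydro-4H-chromen-4-one | COc1ccc([C@@H]2CC(=O)c3c(cc(O)c(C/C=C(\C)CCC=C(C)C)c3O)O2)cc1OC | target

Total steps: 8. Longest linear sequence: 6 steps (steps 1, 2, 5, 6, 7, 8; the branch through steps 3 and 4 is equally long).

Steps most likely to fail

Step 7. The alkylidene formed at the C2 vinyl group may fail to engage the enol ether olefin, which is twisted out of the plane of ring A and screened by the neighbouring silyloxy group. The result would be intermolecular metathesis at the vinyl group or no turnover. The fallback replaces the open diene by a silicon-bridged, planarised one. It sets out from 9: tBu2Si(OTf)2 and Et3N in CH2Cl2 at 0 °C should silylate O2 and then enolise the ketone intramolecularly, tying O2 and the enol oxygen into (S)-2,2-di-tert-butyl-5-[1-(3,4-dimethoxyphenyl)allyloxy]-8-geranyl-4-methylene-7-(triisopropylsilyloxy)-4H-1,3,2-benzodioxasiline F1. In this diene the enol ether olefin lies in the plane of ring A, carries no flanking silyl ether and points its CH2 terminus at the allyl ether. Ring closure under the conditions of step 7 should give the O4,O5-di-tert-butylsilylene-bridged (2S)-2-(3,4-dimethoxyphenyl)-6-geranyl-7-(triisopropylsilyloxy)-2H-chromene F2. Bu4NF and AcOH in THF then remove the silylene and the triisopropylsilyl group, and the fallback comes back to the route at 12.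

Step 5. The chelated, doubly ortho-substituted aryloxide may attack the allyliridium intermediate slowly, and may react through O2 or through ring carbon C5, or twice. The product ether may also lose enantiomeric purity by reversible ionisation. The fallback forms the O–C2 bond by SN2 displacement with inversion and makes the vinyl group afterwards. It sets out from 4: Mitsunobu etherification (PPh3, DIAD, toluene, 0 °C) with (R)-3-chloro-1-(3,4-dimethoxyphenyl)propan-1-ol F3 should engage the less hindered O6 and give 1-[6-[(1S)-3-chloro-1-(3,4-dimethoxyphenyl)propoxy]-3-geranyl-2-hydroxy-4-(triisopropylsilyloxy)phenyl]ethanone F4. F3 would come from commercial 3-chloro-1-(3,4-dimethoxyphenyl)propan-1-one by Corey–Bakshi–Shibata reduction with BH3·SMe2 and the catalyst enantiomer that gives the R alcohol. Displacement of chloride with PhSeNa, preformed from (PhSe)2 and NaBH4 in EtOH/THF, should give the corresponding (1S)-3-(phenylselanyl)propyl ether F5. Oxidation with H2O2 and pyridine in CH2Cl2 at 0 °C to rt, followed by syn-elimination of the selenoxide through its only β-hydrogens, should form the terminal vinyl group, and the fallback comes back to the route at 9.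

Step 2. The silyl group may distribute between O4 and O6, or the reaction may run on to the 4,6-bis-silyl ether, because in 3 both hydroxyls have one ortho substituent. The fallback reverses the order of the two operations on ring A. It sets out from 1: silylation of the symmetric triol (TIPSCl, Et3N, CH2Cl2, −20 °C), in which O4 is the only unflanked hydroxyl that cannot chelate the carbonyl, should give 1-[2,6-dihydroxy-4-(triisopropylsilyloxy)phenyl]ethanone F6. C-Geranylation of F6 with 2 (DBU, THF, rt), in which the two free ring positions are again equivalent, comes back to the route at 4.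

Further compounds
F1 | step 7 | (S)-2,2-di-tert-butyl-5-[1-(3,4-dimethoxyphenyl)allyloxy]-8-geranyl-4-methylene-7-(triisopropylsilyloxy)-4H-1,3,2-benzodioxasiline | C=C[C@H](Oc1cc(O[Si](C(C)C)(C(C)C)C(C)C)c(C/C=C(\C)CCC=C(C)C)c2c1C(=C)O[Si](C(C)(C)C)(C(C)(C)C)O2)c1ccc(OC)c(OC)c1
F2 | step 7 | O4,O5-di-tert-butylsilylene-bridged (2S)-2-(3,4-dimethoxyphenyl)-6-geranyl-7-(triisopropylsilyloxy)-2H-chromene-4,5-diol | COc1ccc([C@@H]2C=C3O[Si](C(C)(C)C)(C(C)(C)C)Oc4c(C/C=C(\C)CCC=C(C)C)c(O[Si](C(C)C)(C(C)C)C(C)C)cc(O2)c34)cc1OC
F3 | step 5 | (R)-3-chloro-1-(3,4-dimethoxyphenyl)propan-1-ol | ClCC[C@@H](O)c1ccc(OC)c(OC)c1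
F4 | step 5 | 1-[6-[(1S)-3-chloro-1-(3,4-dimethoxyphenyl)propoxy]-3-geranyl-2-hydroxy-4-(triisopropylsilyloxy)phenyl]ethanone | ClCC[C@H](Oc1cc(O[Si](C(C)C)(C(C)C)C(C)C)c(C/C=C(\C)CCC=C(C)C)c(O)c1C(C)=O)c1ccc(OC)c(OC)c1
F5 | step 5 | 1-[6-[(1S)-1-(3,4-dimethoxyphenyl)-3-(phenylselanyl)propoxy]-3-geranyl-2-hydroxy-4-(triisopropylsilyloxy)phenyl]ethanone | c1ccccc1[Se]CC[C@H](Oc1cc(O[Si](C(C)C)(C(C)C)C(C)C)c(C/C=C(\C)CCC=C(C)C)c(O)c1C(C)=O)c1ccc(OC)c(OC)c1
F6 | step 2 | 1-[2,6-dihydroxy-4-(triisopropylsilyloxy)phenyl]ethanone | CC(=O)c1c(O)cc(O[Si](C(C)C)(C(C)C)C(C)C)cc1O
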